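At early times the substrate of the elm run falls as a first-order decay, with a constant of 0.545 min⁻¹ read between 1.33 min and 5.00 min. Target trails it, gives its highest reading of 42.4% at 5.00 min, and reads 21.5% at 20.0 min.

| flask | substrate | capture agent | remark | time |
|---|---|---|---|---|
| elm | 0.15 M | 2 mM | run made earlier |  |
| flask | 0.10 M | 2.00 mM |  | 3.0 h |

elm run (percent of the substrate charged)

| time / min | target / % | substrate / % |
|---|---|---|
| 1.33 | 9.6 | 44.3 |
| 2.50 | 27.6 | 22.3 |
| 5.00 | 42.4 | 6.0 |
| 10.0 | 28.7 | 0.7 |
| 20.0 | 21.5 | 0.7 |

(each reading ± 1 percentage point)

- the best time, 3.0 h at the latest, for target
- the amount of target, in percent of the substrate charged, at that time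

- what was read earlier has a scatter of 1 percentage point, one standard deviation

The bench rule for a chain of first-order steps is that percent against time does not depend on the charge, so the flask, with 0.10 M of substrate instead of 0.15 M, should repeat the elm curve. The rule stops where a partner enters bimolecularly, and the candidate here is the capture agent. The capture agent charged over the substrate charged, counted one to one, is the capture ceiling C: 2.00% in the flask and 1.33% in the elm run. The elm fall of target after its highest reading is 21 percentage points, far more than that run's ceiling, so one-to-one capture cannot account for it. The reckoning here therefore keeps the elm curve for the flask: a best near 5.00 min of about 42.4%, give or take C.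

The forecast differs, with 58% at 0.1 h, on the suggestion “that a by-product destroys target once the 2 mM capture agent is exhausted”.

The flask reaches 42.9% of target at 5.19 min.

    intermediate A → intermediate B (k = 0.170 s⁻¹)
    substrate → intermediate A (k = 0.0100 s⁻¹)
    intermediate C + capture agent → trapped intermediate (k = 0.380 M⁻¹ s⁻¹)
    intermediate C → target (k = 0.0630 s⁻¹)
    intermediate B → intermediate C (k = 0.00920 s⁻¹)
    target ⇌ isomer of the product (K = 3.80, k = 0.00480 s⁻¹)

Target and isomer of the product relax with a half-life of 1.91 min, short against 3.0 h, and at 3.00 h the flask stands under thermodynamic control with 20.6% target beside 78.5% isomer of the product. With 55% of the capture agent left, the flask's C gives 0.900% of the substrate charged as captured, and the flask holds 0.900% trapped intermediate. Going from the elm ceiling of 1.33% to the flask's 2.00% by the amount of substrate alone, the highest target, free of scatter, goes from 42.9% to 42.9%.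

The earlier runs and the new flask are calculated with constants of no real substance; noise was put on by code.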